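**Retrosynthetic overview**
1. Target ⇐ its C-15 silyl ether ⇐ ring-closing metathesis forming C1=C10; the ten-membered ring is closed last.
2. C9–C10 ⇐ Morita–Baylis–Hillman addition of acrolein to a C-9 α-acyloxy aldehyde (8,9-anti).
3. C7–C8 ⇐ aminocatalytic SN2′ alkylation of 2-oxoethyl (R)-2-methylbutanoate with a (5R)-3-(bromomethyl)butenolide; this sets C-7 and C-8, brings in the ester and turns the butenolide into the α-methylene lactone (new reaction).
4. Butenolide (first ring) ⇐ carbonylative lactonisation of a (Z)-γ-iodo allylic alcohol ⇐ catalytic asymmetric alkynylation of an (E)-enal (C-6, first stereocentre).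
5. Enal ⇐ mono-silylated butynediol (hydroalumination/iodination, Negishi coupling, oxidation); acyl donor ⇐ tiglic acid by asymmetric hydrogenation.

Assumption: the mono-TBDPS ether of but-2-yne-1,4-diol, but-3-en-1-ylzinc bromide (THF solution) and TBS propargyl ether are bought as such; labels C-1 to C-15 follow germacrane numbering (lactone oxygen on C-6, ring fusion C-7, ester on C-8, carbinol C-9, CHO = C-14, CH2OH = C-15).

**Route**

Step 1
Reactants: 1 4-[(tert-butyldiphenylsilyl)oxy]but-2-yn-1-ol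
Product: 3 (Z)-4-[(tert-butyldiphenylsilyl)oxy]-3-iodobut-2-en-1-ol, via alkenylaluminate 2 (not isolated)
Conditions: NaAlH2(OCH2CH2OCH3)2 (1.5 equiv), THF, 0 °C; then I2, −78 °C
Reagents that add atoms: iodine, II
Why: Alkoxide-directed trans-hydroalumination of the propargylic alcohol puts hydride on the carbon next to the carbinol and aluminium on the distal carbon inside a five-membered oxaluminole, and iodinolysis with retention gives the (Z)-vinyl iodide that fixes the later C4=C5 geometry (hydroalumination–iodination, no stereocentre).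

Step 2
Reactants: 3 (Z)-4-[(tert-butyldiphenylsilyl)oxy]-3-iodobut-2-en-1-ol; 4 but-3-en-1-ylzinc bromide
Product: 5 (E)-3-{[(tert-butyldiphenylsilyl)oxy]methyl}hepta-2,6-dien-1-ol
Conditions: PdCl2(dppf) (3 mol %), 4 (2.5 equiv), THF, 50 °C
Reagents that add atoms: none
Why: Negishi sp2–sp3 coupling proceeds with retention at the vinyl iodide, so the butenyl chain ends up cis to the CH2OH carbon (C-6) as the ring later requires, and alkylzinc halides tolerate the free hydroxyl.

Step 3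
Reactants: 5 (E)-3-{[(tert-butyldiphenylsilyl)oxy]methyl}hepta-2,6-dien-1-ol
Product: 6 (E)-3-{[(tert-butyldiphenylsilyl)oxy]methyl}hepta-2,6-dienal
Conditions: MnO2 (15 equiv), CH2Cl2, rt
Reagents that add atoms: none
Why: MnO2 oxidises the primary allylic alcohol selectively under neutral conditions that do not isomerise the trisubstituted enal (allylic oxidation).

Step 4
Reactants: 6 (E)-3-{[(tert-butyldiphenylsilyl)oxy]methyl}hepta-2,6-dienal; 7 tert-butyldimethyl(prop-2-yn-1-yloxy)silane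
Product: 9 (4R,5E)-1-[(tert-butyldimethylsilyl)oxy]-6-{[(tert-butyldiphenylsilyl)oxy]methyl}deca-5,9-dien-2-yn-4-ol, via alkynyl(methyl)zinc 8 (not isolated)
Conditions: Me2Zn (3 equiv), (S,S)-ProPhenol (10 mol %), Ph3PO (20 mol %), toluene, 4 °C
Reagents that add atoms: none
Why: Dinuclear zinc–ProPhenol-catalysed asymmetric alkynylation of an enal, in which the chiral pocket delivers the zinc acetylide to the Si face of the aldehyde and so sets C-6 as R, the first stereocentre of the main chain (the ligand antipode is chosen for Si-face delivery).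

Step 5
Reactants: 9 (4R,5E)-1-[(tert-butyldimethylsilyl)oxy]-6-{[(tert-butyldiphenylsilyl)oxy]methyl}deca-5,9-dien-2-yn-4-ol
Product: 11 (2Z,4R,5E)-1-[(tert-butyldimethylsilyl)oxy]-6-{[(tert-butyldiphenylsilyl)oxy]methyl}-2-iododeca-2,5,9-trien-4-ol, via alkenylaluminate 10 (not isolated)
Conditions: NaAlH2(OCH2CH2OCH3)2 (2 equiv), THF, −20 to 0 °C; then I2, −78 °C
Reagents that add atoms: iodine, II
Why: The same carbinol-directed trans-hydroalumination–iodination places H on C-7 and iodine on C-11 cis to the C-6 carbinol, without touching the isolated alkenes or the C-6 stereocentre (low temperature suppresses loss of the silyloxy group to an allene).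

Step 6
Reactants: 11 (2Z,4R,5E)-1-[(tert-butyldimethylsilyl)oxy]-6-{[(tert-butyldiphenylsilyl)oxy]methyl}-2-iododeca-2,5,9-trien-4-ol
Product: 12 (5R)-3-{[(tert-butyldimethylsilyl)oxy]methyl}-5-[(1E)-2-{[(tert-butyldiphenylsilyl)oxy]methyl}hexa-1,5-dien-1-yl]furan-2(5H)-one
Conditions: PdCl2(PPh3)2 (5 mol %), CO (1 atm), K2CO3, THF, 40 °C
Reagents that add atoms: carbon monoxide, [C-]#[O+]
Why: Palladium-catalysed carbonylative lactonisation of a (Z)-γ-iodo allylic alcohol (oxidative addition, CO insertion, capture of the acyl–palladium by the cis hydroxyl) builds the butenolide with C-6 untouched because its C–O bond is never broken.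

Step 7
Reactants: 12 (5R)-3-{[(tert-butyldimethylsilyl)oxy]methyl}-5-[(1E)-2-{[(tert-butyldiphenylsilyl)oxy]methyl}hexa-1,5-dien-1-yl]furan-2(5H)-one
Product: 13 (5R)-3-(bromomethyl)-5-[(1E)-2-{[(tert-butyldiphenylsilyl)oxy]methyl}hexa-1,5-dien-1-yl]furan-2(5H)-one
Conditions: Ph3PBr2 (1.2 equiv), CH2Cl2, 0 °C to rt
Reagents that add atoms: dibromotriphenylphosphorane, BrP(Br)(c1ccccc1)(c1ccccc1)c1ccccc1
Why: Dibromotriphenylphosphorane converts the primary allylic TBS ether directly into the bromide through an alkoxyphosphonium ion and SN2 attack by bromide, while the bulkier TBDPS ether is left intact.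

Step 8
Reactants: 14 (E)-2-methylbut-2-enoic acid (tiglic acid)
Product: 15 (R)-2-methylbutanoic acid
Conditions: H2 (1.5 atm), Ru(OAc)2[(R)-H8-BINAP] (0.5 mol %), MeOH, 15 °C
Reagents that add atoms: none
Why: Carboxylate-directed asymmetric hydrogenation of an α,β-unsaturated acid on the ruthenium–biaryl diphosphine catalyst adds H2 to one enantioface and sets the side-chain centre as R.

Step 9
Reactants: 15 (R)-2-methylbutanoic acid; 16 (Z)-but-2-ene-1,4-diol
Product: 17 (Z)-but-2-ene-1,4-diyl bis[(2R)-2-methylbutanoate]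
Conditions: 15 (2.1 equiv), DCC (2.2 equiv), DMAP (10 mol %), CH2Cl2, 0 °C to rt
Reagents that add atoms: none
Why: Steglich esterification of both primary allylic hydroxyls proceeds at 0 °C without disturbing the α-stereocentre of the acid.

Step 10
Reactants: 17 (Z)-but-2-ene-1,4-diyl bis[(2R)-2-methylbutanoate]
Product: 19 2-oxoethyl (2R)-2-methylbutanoate, via ozonide 18 (not isolated)
Conditions: O3, CH2Cl2, −78 °C; then Me2S, −78 °C to rt
Reagents that add atoms: ozone, [O-][O+]=O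
Why: Ozonolysis with reductive work-up cleaves the symmetric alkene into two molecules of the α-acyloxy aldehyde, with the remote stereocentre unaffected.

Step 11
Reactants: 13 (5R)-3-(bromomethyl)-5-[(1E)-2-{[(tert-butyldiphenylsilyl)oxy]methyl}hexa-1,5-dien-1-yl]furan-2(5H)-one; 19 2-oxoethyl (2R)-2-methylbutanoate
Product: 21 (1R)-1-[(2R,3S)-2-[(1E)-2-{[(tert-butyldiphenylsilyl)oxy]methyl}hexa-1,5-dien-1-yl]-4-methylidene-5-oxooxolan-3-yl]-2-oxoethyl (2R)-2-methylbutanoate, via DABCO allylammonium bromide 20 (not isolated)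
Conditions: DABCO (1.05 equiv), CH2Cl2, 0 °C, 30 min; then 19 (2 equiv), (S)-α,α-diphenylprolinol trimethylsilyl ether (20 mol %), −20 °C
Reagents that add atoms: none
Why: Proposed new method: the DABCO salt 20 is a cationic Baylis–Hillman-type electrophile that the (E)-enamine of 19 attacks at C-7 by SN2′ addition–elimination on the ring face anti to the C-6 alkenyl group (6,7-trans, 7S), while the diphenyl(silyloxy)methyl group screens one enamine face (8R, the matched pairing for a synclinal transition state with the lactone carbonyl under the enamine nitrogen), and loss of DABCO unveils the exo-methylene lactone; the closest known reactions are the aminocatalytic α-alkylation of aldehydes with 2-(bromomethyl)acrylates and the amine-mediated SN2–SN2′ substitution of Baylis–Hillman bromides, neither shown on a β-substituted cyclic butenolide or for two adjacent stereocentres.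

Step 12
Reactants: 21 (1R)-1-[(2R,3S)-2-[(1E)-2-{[(tert-butyldiphenylsilyl)oxy]methyl}hexa-1,5-dien-1-yl]-4-methylidene-5-oxooxolan-3-yl]-2-oxoethyl (2R)-2-methylbutanoate; 22 acrolein (prop-2-enal)
Product: 23 (1R,2S)-1-[(2R,3S)-2-[(1E)-2-{[(tert-butyldiphenylsilyl)oxy]methyl}hexa-1,5-dien-1-yl]-4-methylidene-5-oxooxolan-3-yl]-3-formyl-2-hydroxybut-3-en-1-yl (2R)-2-methylbutanoate
Conditions: 22 (5 equiv), quinuclidine (30 mol %), MeOH (1 equiv), THF, 0 °C
Reagents that add atoms: none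
Why: Morita–Baylis–Hillman reaction of acrolein with the strongly activated α-acyloxy aldehyde, in which Felkin–Anh (polar) addition anti to the C-8 acyloxy group gives the 8,9-anti carbinol (9S) and the lactone methylene cannot turn over because C-11 carries no hydrogen.

Step 13
Reactants: 23 (1R,2S)-1-[(2R,3S)-2-[(1E)-2-{[(tert-butyldiphenylsilyl)oxy]methyl}hexa-1,5-dien-1-yl]-4-methylidene-5-oxooxolan-3-yl]-3-formyl-2-hydroxybut-3-en-1-yl (2R)-2-methylbutanoate
Product: 24 (3aS,4R,5S,6E,10E,11aR)-10-{[(tert-butyldiphenylsilyl)oxy]methyl}-6-formyl-5-hydroxy-3-methylidene-2-oxo-2,3,3a,4,5,8,9,11a-octahydrocyclodeca[b]furan-4-yl (2R)-2-methylbutanoate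
Conditions: second-generation Hoveyda–Grubbs catalyst, RuCl2(H2IMes)(=CH-C6H4-2-OiPr) (15 mol %), 1,4-benzoquinone (30 mol %), toluene (1 mM), 80 °C
Reagents that add atoms: none
Why: Ring-closing metathesis between the terminal alkene and the 2-substituted acrolein unit closes the ten-membered ring, which can only hold the ring-cis C1=C10 alkene (also the preferred enal geometry with CHO trans to C-2), helped by the cis C4=C5 alkene and the trans-fused lactone as turn elements; no stereocentre is formed.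

Step 14
Reactants: 24 (3aS,4R,5S,6E,10E,11aR)-10-{[(tert-butyldiphenylsilyl)oxy]methyl}-6-formyl-5-hydroxy-3-methylidene-2-oxo-2,3,3a,4,5,8,9,11a-octahydrocyclodeca[b]furan-4-yl (2R)-2-methylbutanoate
Product: 25 (3aS,4R,5S,6E,10E,11aR)-6-formyl-5-hydroxy-10-(hydroxymethyl)-3-methylidene-2-oxo-2,3,3a,4,5,8,9,11a-octahydrocyclodeca[b]furan-4-yl (2R)-2-methylbutanoate
Conditions: HF·pyridine, pyridine, THF, 0 °C to rt
Reagents that add atoms: none
Why: Buffered fluoride desilylation frees the primary allylic alcohol under mildly acidic conditions that leave the enal and α-methylene lactone intact and do not promote 8→9 acyl migration.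

**Compound list**
1 | 4-[(tert-butyldiphenylsilyl)oxy]but-2-yn-1-ol | OCC#CCO[Si](c1ccccc1)(c1ccccc1)C(C)(C)C | starting material
2 | sodium 3-{[(tert-butyldiphenylsilyl)oxy]methyl}-2,2-bis(2-methoxyethoxy)-2,5-dihydro-1,2-oxaluminol-2-uide (alkenylaluminate) | [Na+].COCCO[Al-]1(OCCOC)OCC=C1CO[Si](c1ccccc1)(c1ccccc1)C(C)(C)C | intermediate
3 | (Z)-4-[(tert-butyldiphenylsilyl)oxy]-3-iodobut-2-en-1-ol | OC/C=C(\I)CO[Si](c1ccccc1)(c1ccccc1)C(C)(C)C | intermediate
4 | but-3-en-1-ylzinc bromide | C=CCC[Zn]Br | starting material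
5 | (E)-3-{[(tert-butyldiphenylsilyl)oxy]methyl}hepta-2,6-dien-1-ol | OC/C=C(\CCC=C)CO[Si](c1ccccc1)(c1ccccc1)C(C)(C)C | intermediate
6 | (E)-3-{[(tert-butyldiphenylsilyl)oxy]methyl}hepta-2,6-dienal | O=C/C=C(\CCC=C)CO[Si](c1ccccc1)(c1ccccc1)C(C)(C)C | intermediate
7 | tert-butyldimethyl(prop-2-yn-1-yloxy)silane | C#CCO[Si](C)(C)C(C)(C)C | starting material
8 | {3-[(tert-butyldimethylsilyl)oxy]prop-1-yn-1-yl}(methyl)zinc | C[Zn]C#CCO[Si](C)(C)C(C)(C)C | intermediate
9 | (4R,5E)-1-[(tert-butyldimethylsilyl)oxy]-6-{[(tert-butyldiphenylsilyl)oxy]methyl}deca-5,9-dien-2-yn-4-ol | O[C@@H](C#CCO[Si](C)(C)C(C)(C)C)/C=C(\CCC=C)CO[Si](c1ccccc1)(c1ccccc1)C(C)(C)C | intermediate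
10 | sodium cyclic alkenylaluminate of 9 (5R; Al on C-11, O on C-6) | [Na+].COCCO[Al-]1(OCCOC)O[C@@H](C=C1CO[Si](C)(C)C(C)(C)C)/C=C(\CCC=C)CO[Si](c1ccccc1)(c1ccccc1)C(C)(C)C | intermediate
11 | (2Z,4R,5E)-1-[(tert-butyldimethylsilyl)oxy]-6-{[(tert-butyldiphenylsilyl)oxy]methyl}-2-iododeca-2,5,9-trien-4-ol | O[C@@H](/C=C(\I)CO[Si](C)(C)C(C)(C)C)/C=C(\CCC=C)CO[Si](c1ccccc1)(c1ccccc1)C(C)(C)C | intermediate
12 | (5R)-3-{[(tert-butyldimethylsilyl)oxy]methyl}-5-[(1E)-2-{[(tert-butyldiphenylsilyl)oxy]methyl}hexa-1,5-dien-1-yl]furan-2(5H)-one | O=C1O[C@@H](C=C1CO[Si](C)(C)C(C)(C)C)/C=C(\CCC=C)CO[Si](c1ccccc1)(c1ccccc1)C(C)(C)C | intermediate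
13 | (5R)-3-(bromomethyl)-5-[(1E)-2-{[(tert-butyldiphenylsilyl)oxy]methyl}hexa-1,5-dien-1-yl]furan-2(5H)-one | O=C1O[C@@H](C=C1CBr)/C=C(\CCC=C)CO[Si](c1ccccc1)(c1ccccc1)C(C)(C)C | intermediate
14 | (E)-2-methylbut-2-enoic acid (tiglic acid) | C/C=C(\C)C(=O)O | starting material
15 | (R)-2-methylbutanoic acid | CC[C@@H](C)C(=O)O | intermediate
16 | (Z)-but-2-ene-1,4-diol | OC/C=C\CO | starting material
17 | (Z)-but-2-ene-1,4-diyl bis[(2R)-2-methylbutanoate] | CC[C@@H](C)C(=O)OC/C=C\COC(=O)[C@H](C)CC | intermediate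
18 | 3,5-bis({[(2R)-2-methylbutanoyl]oxy}methyl)-1,2,4-trioxolane (ozonide) | CC[C@@H](C)C(=O)OCC1OOC(COC(=O)[C@H](C)CC)O1 | intermediate
19 | 2-oxoethyl (2R)-2-methylbutanoate | CC[C@@H](C)C(=O)OCC=O | intermediate
20 | 1-{[(5R)-5-[(1E)-2-{[(tert-butyldiphenylsilyl)oxy]methyl}hexa-1,5-dien-1-yl]-2-oxo-2,5-dihydrofuran-3-yl]methyl}-4-aza-1-azoniabicyclo[2.2.2]octane bromide | [Br-].O=C1O[C@@H](C=C1C[N+]23CCN(CC2)CC3)/C=C(\CCC=C)CO[Si](c4ccccc4)(c4ccccc4)C(C)(C)C | intermediate
21 | (1R)-1-[(2R,3S)-2-[(1E)-2-{[(tert-butyldiphenylsilyl)oxy]methyl}hexa-1,5-dien-1-yl]-4-methylidene-5-oxooxolan-3-yl]-2-oxoethyl (2R)-2-methylbutanoate | C=C1C(=O)O[C@H](/C=C(\CCC=C)CO[Si](c2ccccc2)(c2ccccc2)C(C)(C)C)[C@H]1[C@@H](OC(=O)[C@H](C)CC)C=O | intermediate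
22 | acrolein (prop-2-enal) | C=CC=O | starting material
23 | (1R,2S)-1-[(2R,3S)-2-[(1E)-2-{[(tert-butyldiphenylsilyl)oxy]methyl}hexa-1,5-dien-1-yl]-4-methylidene-5-oxooxolan-3-yl]-3-formyl-2-hydroxybut-3-en-1-yl (2R)-2-methylbutanoate | C=C1C(=O)O[C@H](/C=C(\CCC=C)CO[Si](c2ccccc2)(c2ccccc2)C(C)(C)C)[C@H]1[C@@H](OC(=O)[C@H](C)CC)[C@@H](O)C(=C)C=O | intermediate
24 | (3aS,4R,5S,6E,10E,11aR)-10-{[(tert-butyldiphenylsilyl)oxy]methyl}-6-formyl-5-hydroxy-3-methylidene-2-oxo-2,3,3a,4,5,8,9,11a-octahydrocyclodeca[b]furan-4-yl (2R)-2-methylbutanoate | C=C1C(=O)O[C@@H]2/C=C(/CO[Si](c3ccccc3)(c3ccccc3)C(C)(C)C)CC/C=C(/C=O)[C@H](O)[C@H](OC(=O)[C@H](C)CC)[C@@H]12 | intermediate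
25 | (3aS,4R,5S,6E,10E,11aR)-6-formyl-5-hydroxy-10-(hydroxymethyl)-3-methylidene-2-oxo-2,3,3a,4,5,8,9,11a-octahydrocyclodeca[b]furan-4-yl (2R)-2-methylbutanoate (CNP0331447.12) | C=C1C(=O)O[C@@H]2/C=C(/CO)CC/C=C(/C=O)[C@H](O)[C@H](OC(=O)[C@H](C)CC)[C@@H]12 | target

**Step count and risks**
Total: 14 steps. Longest linear sequence: 11 steps (steps 1–7, then 11–14); steps 8–10 make the acyl donor in parallel.

Step 11, the proposed SN2′ alkylation, is the most likely to fail. The enamine could attack the CH2–N carbon instead of C-7, the γ-proton at C-6 could be lost to base, or the C-7/C-8 pairing could prove mismatched. The fallback is known chemistry. It sets out from 13: zinc-mediated Barbier allylation with 2,2-dimethoxyacetaldehyde (Zn dust, THF/sat. aq. NH4Cl, 0 °C) goes through a chair transition state on the face anti to the C-6 substituent and gives (4R,5R)-5-[(1E)-2-{[(tert-butyldiphenylsilyl)oxy]methyl}hexa-1,5-dien-1-yl]-4-[(1R)-1-hydroxy-2,2-dimethoxyethyl]-3-methylideneoxolan-2-one F1. Esterification with 15 (DCC, DMAP, CH2Cl2) gives the ester acetal F2. Acetal hydrolysis (TFA/H2O, CHCl3, 0 °C) comes back to the route at 21.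

Step 12, the acrolein Baylis–Hillman reaction, is the second risk. The 8,9-anti selectivity may be modest, the amine may epimerise C-8 of the α-acyloxy aldehyde, and the acyl group may migrate from O-8 to O-9. The fallback replaces the amine-catalysed addition by an organochromium addition to a masked enal. It sets out from 21: Nozaki–Hiyama–Kishi coupling with 2-bromo-3,3-diethoxyprop-1-ene (CrCl2, NiCl2 cat., DMF, rt; Felkin addition) gives the diethyl acetal of the adduct F3. Mild hydrolysis (PPTS, acetone/H2O, rt) comes back at 23.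

Step 13, the ring-closing metathesis, is the third risk. A trisubstituted, electron-poor alkene must form in a ten-membered ring, and dimerisation or catalyst stalling on the enal and the allylic alcohol are possible. The fallback closes the ring at C9–C10 instead. It sets out from 21 and skips step 12: cross-metathesis of the terminal alkene with acrolein (second-generation Hoveyda–Grubbs catalyst, CH2Cl2, 40 °C) gives the (E)-enal aldehyde F4. α-Iodination (I2, pyridine, DMAP cat., CH2Cl2, 0 °C) gives the (Z)-α-iodoenal F5. Nozaki–Hiyama–Kishi macrocyclisation (CrCl2, NiCl2 cat., DMSO/THF, 2 mM, rt) joins C-10 to the C-9 aldehyde with retention of alkene geometry and comes back at 24.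

Further compounds
F1 | step 11 | (4R,5R)-5-[(1E)-2-{[(tert-butyldiphenylsilyl)oxy]methyl}hexa-1,5-dien-1-yl]-4-[(1R)-1-hydroxy-2,2-dimethoxyethyl]-3-methylideneoxolan-2-one | C=C1C(=O)O[C@H](/C=C(\CCC=C)CO[Si](c2ccccc2)(c2ccccc2)C(C)(C)C)[C@H]1[C@@H](O)C(OC)OC
F2 | step 11 | (1R)-1-[(2R,3S)-2-[(1E)-2-{[(tert-butyldiphenylsilyl)oxy]methyl}hexa-1,5-dien-1-yl]-4-methylidene-5-oxooxolan-3-yl]-2,2-dimethoxyethyl (2R)-2-methylbutanoate | C=C1C(=O)O[C@H](/C=C(\CCC=C)CO[Si](c2ccccc2)(c2ccccc2)C(C)(C)C)[C@H]1[C@@H](OC(=O)[C@H](C)CC)C(OC)OC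
F3 | step 12 | (1R,2S)-1-[(2R,3S)-2-[(1E)-2-{[(tert-butyldiphenylsilyl)oxy]methyl}hexa-1,5-dien-1-yl]-4-methylidene-5-oxooxolan-3-yl]-3-(diethoxymethyl)-2-hydroxybut-3-en-1-yl (2R)-2-methylbutanoate | C=C1C(=O)O[C@H](/C=C(\CCC=C)CO[Si](c2ccccc2)(c2ccccc2)C(C)(C)C)[C@H]1[C@@H](OC(=O)[C@H](C)CC)[C@@H](O)C(=C)C(OCC)OCC
F4 | step 13 | (1R)-1-[(2R,3S)-2-[(1E,5E)-2-{[(tert-butyldiphenylsilyl)oxy]methyl}-7-oxohepta-1,5-dien-1-yl]-4-methylidene-5-oxooxolan-3-yl]-2-oxoethyl (2R)-2-methylbutanoate | C=C1C(=O)O[C@H](/C=C(\CC/C=C/C=O)CO[Si](c2ccccc2)(c2ccccc2)C(C)(C)C)[C@H]1[C@@H](OC(=O)[C@H](C)CC)C=O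
F5 | step 13 | (1R)-1-[(2R,3S)-2-[(1E,5Z)-2-{[(tert-butyldiphenylsilyl)oxy]methyl}-6-iodo-7-oxohepta-1,5-dien-1-yl]-4-methylidene-5-oxooxolan-3-yl]-2-oxoethyl (2R)-2-methylbutanoate | C=C1C(=O)O[C@H](/C=C(\CC/C=C(\I)C=O)CO[Si](c2ccccc2)(c2ccccc2)C(C)(C)C)[C@H]1[C@@H](OC(=O)[C@H](C)CC)C=O
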